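## The problem

The target is an 8-O-4′ neolignan. Ring A (4-hydroxy-3-methoxyphenyl) sits on C7 of a glycerol chain C7–C8–C9 with hydroxyls on C7 and C9, and the C8 oxygen is bonded to C4′ of ring B (4-acetyl-2,6-dimethoxyphenyl). No ring has to be closed; the difficulty is one secondary alkyl aryl ether that is hindered on both sides, with C4′ between two methoxy-bearing carbons and C8 between two oxygenated carbons. The stereocentres are adjacent, 7R and 8S (erythro). C8 can be bought as a glyceric acid derivative, and its oxygen can steer a hydride onto a C7 ketone through a chelate, so one purchased centre can set the other. Several groups are fragile: the benzylic carbinol C7, para to an oxygen of ring A, ionises under acid and then loses its configuration; the C8 hydrogen becomes acidic whenever a carbonyl is attached to C8; the aryl methyl ketone tolerates neither hydrides nor organometallic reagents and must appear late; and the phenol must stay masked through the basic steps. Direct ether formation would have to join a hindered alkoxide to a 2,6-disubstituted arene, or a hindered phenoxide to a secondary carbon with inversion, and both invite elimination, silyl migration or epimerisation. The way out lies in the pattern of ring B: C4′ lies between the oxygen-bearing carbons C3′ and C5′ with the acetyl carbon C1′ opposite, which is C2 of a cyclohexane-1,3-dione whose C5 carries a carboxyl group. C4′ can therefore enter as a carbenoid carbon that takes up the C8 hydroxyl, and ring B can be aromatised afterwards.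

## Retrosynthesis

**Protecting groups.** Target 20 is traced to phenol 19 by cutting the O–Si bonds at O7 and O9, and 19 to benzyl ether 18 by cutting the O–CH2Ph bond on ring A. Silyl ethers are chosen for the chain because fluoride removes them without acid at the benzylic centre; an acetal across O7 and O9 would need acid at the very end. Benzyl is chosen for the phenol because it survives carbonate bases, Grignard reagents and both metal-mediated steps; an aryl silyl ether would be at risk in the phenol methylation. The benzyl group is removed first, while the bulky silyl ether still shields the benzylic C7–O bond from hydrogenolysis.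

**Acetyl group.** Ketone 18 is cut at the CO–CH3 bond to methyl ester 16, with Weinreb amide 17 as a passing intermediate. Carrying the acetyl group from the start would put a second enolisable ketone through the enolisation and oxidation used to aromatise ring B, and the commercial dione bears an ester, not an acetyl group. The forward step must add one methyl group and stop.

**Ring B as an arene.** Ester 16 is cut at its two O–CH3 bonds to resorcinol 15, and 15 is taken back by formal addition of H2 to the 2-alkoxy cyclohexane-1,3-dione 12; bis-silyl dienol ether 13 and aryl silyl ether 14 are passing intermediates. The dione fixes the 1,2,3-trioxygenated pattern and the para carboxyl group without any substitution on an arene. The forward dehydrogenation must spare silyl ethers and the electron-rich benzylic C7–H, which excludes quinone oxidants and acid-generating halogenations and points to a palladium-mediated route through the silyl dienol ether.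

**The ether bond.** Dione 12 is cut at O–C4′ into alcohol 9 and diazo dione 11. Against the neighbouring cut at C8–O, this one leaves the C8 stereocentre untouched. Against an arylation of 9 with a preformed 2,6-dimethoxyaryl electrophile, it needs no base and no attack on a hindered arene carbon. The precursors are a protected triol with one free hydroxyl and a one-step diazo compound. The forward reaction must be chemoselective for O–H insertion.

**Diazo dione.** Compound 11 is cut at the C=N2 bond to commercial dione ester 10; diazo transfer to the doubly activated methylene is the only operation needed.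

**Telling three hydroxyls apart.** Alcohol 9 is cut at O9–Si to diol 8, 8 is taken back to acetonide 7, and 7 is cut at O7–Si to carbinol 6. The acetonide that arrives with the starting material keeps O8 and O9 masked while O7 is silylated. Its removal then exposes a primary and a secondary hydroxyl that differ enough for selective silylation. Each forward step must leave the benzylic silyl ether in place and must not move it to O8.

**C7 stereocentre.** Carbinol 6 is cut at C7–H to aryl ketone 5. Making the C7–aryl bond by addition to an aldehyde would rely on open-chain induction, whereas reduction of 5 can use a rigid chelate between the carbonyl oxygen and the dioxolane oxygen on C8. The forward reduction must deliver hydride to the face that gives the anti (7R,8S) carbinol.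

**Carbon skeleton.** Ketone 5 is cut at the C7–C1 bond into Weinreb amide 2 and aryl Grignard reagent 4, made from bromide 3; amide 2 comes from commercial glycerate acetonide 1. All carbons of the chain and the C8 configuration are bought, and the acylation must stop at the ketone without enolising C8.

## Roads not taken

Alternative 1: The cut is the C7–C1 bond, made last. Aldehyde A1, which already carries ring B (acetyl masked as a dioxolane) on the C8 oxygen, would be attacked by aryl titanium triisopropoxide A2, a non-chelating reagent of tetravalent titanium, to give carbinol A3. With the C8–OAr bond antiperiplanar to the incoming aryl group, the Felkin–Anh model predicts the required erythro product.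
- Merits: the route is convergent and short, and the hindered ether is made early on a small alpha-hydroxy carbonyl compound, where displacement chemistry is reliable.
- Weak points: A1 is an alpha-aryloxy aldehyde whose C8 hydrogen is acidic, so its configuration is at risk when it is made and when it meets a basic organometallic reagent. C7 rests on a single open-chain 1,2-induction with a large aryloxy group and a silyloxymethyl group competing for the same roles, and a threo by-product would be hard to remove.
- Comparison: this road is shorter by several steps. The chosen plan answers with a C8 that is never next to a carbonyl once the ether exists, and with a C7 set by a chelate before ring B is present.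

Alternative 2: The cut is the C8–O bond from the alkyl side. Nosylate A4, the C8 epimer with O7 silylated, would be displaced with inversion by phenol A5 in the presence of Cs2CO3 to give ether A6.
- Merits: both stereocentres can come from one catalytic asymmetric dihydroxylation, inversion turns threo into erythro, and ring B arrives complete with its acetyl group.
- Weak points: a 2,6-disubstituted phenoxide must attack a secondary carbon next to a silyloxy benzylic carbon, so elimination toward the conjugated ester competes. The C8 hydrogen is alpha to an ester in both A4 and A6 and can epimerise under the carbonate base. The ester of A6 must later be reduced to the C9 alcohol in the presence of the more reactive aryl ketone, which costs the steps that were saved.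
- Comparison: in bond count and convergence this road is better. The chosen plan sets against it a neutral ether formation in which no bond to a stereocentre is made or broken.

Alternative 3: The cut is the C7–H bond. Racemic keto ester A7, which enolises and so interconverts its enantiomers, would be reduced by an NADPH-dependent ketoreductase in a dynamic kinetic resolution to hydroxy ester A8, fixing C7 and C8 together.
- Merits: both centres are set in one catalytic step from a racemate that is easy to assemble, without chiral starting material and with good prospects on scale.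
- Weak points: the enzyme must accept a very large alpha-aryloxy group and give the anti (2R,3R) product; structure alone cannot predict this, so the plan depends on a screening outcome. Ester reduction and ketal removal still follow.
- Comparison: if a suitable enzyme exists, this road is superior in step count and scalability. The chosen plan's stereochemical outcomes follow from substrate models (chiral pool, chelate, retention at oxygen) and do not depend on finding a catalyst.

Key step: step 8

Remark: dione 12 is drawn as the diketone although it should exist largely as its enol. Ring carbons of 12 and 13 that are stereogenic on paper are left undefined, because they are mobile or are lost in step 9.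

## Route

Step 1
Reactants: 1 methyl (4S)-2,2-dimethyl-1,3-dioxolane-4-carboxylate
Product: 2 (4S)-N-methoxy-N,2,2-trimethyl-1,3-dioxolane-4-carboxamide
Conditions: MeNHOMe·HCl, iPrMgCl, THF, −20 °C
Reagents that add atoms: N,O-dimethylhydroxylamine hydrochloride, CNOC.Cl
Why: Weinreb amide formation: the chloromagnesium amide made in the flask acylates on the methyl ester at low temperature, and the dioxolane centre is not enolised, so 4S is kept.

Step 2
Reactants: 3 1-(benzyloxy)-4-bromo-2-methoxybenzene; 2 (4S)-N-methoxy-N,2,2-trimethyl-1,3-dioxolane-4-carboxamide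
Product: 5 [4-(benzyloxy)-3-methoxyphenyl][(4S)-2,2-dimethyl-1,3-dioxolan-4-yl]methanone, via aryl Grignard reagent 4 (not isolated)
Conditions: Mg, I2 (cat.), THF, reflux; then 2, THF, 0 °C; aq. NH4Cl
Reagents that add atoms: none
Why: Grignard formation and Weinreb ketone synthesis: the chelated tetrahedral adduct holds until work-up, so one aryl group adds, and the alpha centre is untouched at 0 °C.

Step 3
Reactants: 5 [4-(benzyloxy)-3-methoxyphenyl][(4S)-2,2-dimethyl-1,3-dioxolan-4-yl]methanone
Product: 6 (R)-[4-(benzyloxy)-3-methoxyphenyl][(4S)-2,2-dimethyl-1,3-dioxolan-4-yl]methanol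
Conditions: Zn(BH4)2, Et2O, −30 to 0 °C
Reagents that add atoms: none
Why: Cram-chelate reduction: zinc bridges the carbonyl oxygen and the dioxolane oxygen on the alpha carbon, and hydride enters from the face of the alpha hydrogen, which gives the anti carbinol (R at the new centre, later C7).

Step 4
Reactants: 6 (R)-[4-(benzyloxy)-3-methoxyphenyl][(4S)-2,2-dimethyl-1,3-dioxolan-4-yl]methanol
Product: 7 {(R)-[4-(benzyloxy)-3-methoxyphenyl][(4S)-2,2-dimethyl-1,3-dioxolan-4-yl]methoxy}(tert-butyl)dimethylsilane
Conditions: TBSOTf, 2,6-lutidine, CH2Cl2, −78 to 0 °C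
Reagents that add atoms: tert-butyldimethylsilyl trifluoromethanesulfonate, CC(C)(C)[Si](C)(C)OS(=O)(=O)C(F)(F)F
Why: Silylation of a secondary benzylic alcohol with a silyl triflate and a hindered pyridine base; the buffered medium leaves the acetonide and the C7 configuration intact.

Step 5
Reactants: 7 {(R)-[4-(benzyloxy)-3-methoxyphenyl][(4S)-2,2-dimethyl-1,3-dioxolan-4-yl]methoxy}(tert-butyl)dimethylsilane
Product: 8 (2S,3R)-3-[4-(benzyloxy)-3-methoxyphenyl]-3-[(tert-butyldimethylsilyl)oxy]propane-1,2-diol
Conditions: CuCl2·2H2O, MeCN, 0 °C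
Reagents that add atoms: none
Why: Mild Lewis-acid hydrolysis of a terminal isopropylidene acetal; hydrated CuCl2 at 0 °C is known to spare secondary silyl ethers, and the low acidity avoids ionisation at the benzylic carbon.

Step 6
Reactants: 8 (2S,3R)-3-[4-(benzyloxy)-3-methoxyphenyl]-3-[(tert-butyldimethylsilyl)oxy]propane-1,2-diol
Product: 9 (1R,2S)-1-[4-(benzyloxy)-3-methoxyphenyl]-1,3-bis[(tert-butyldimethylsilyl)oxy]propan-2-ol
Conditions: TBSCl (1.05 equiv), imidazole, CH2Cl2, 0 °C
Reagents that add atoms: tert-butyldimethylsilyl chloride, CC(C)(C)[Si](C)(C)Cl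
Why: Selective silylation of the primary hydroxyl of a 1,2-diol; imidazole is too weak a base to move the silyl group from O7 to O8.

Step 7
Reactants: 10 methyl 3,5-dioxocyclohexane-1-carboxylate
Product: 11 methyl 4-diazo-3,5-dioxocyclohexane-1-carboxylate
Conditions: 4-acetamidobenzenesulfonyl azide, Et3N, MeCN, 0 °C to rt
Reagents that add atoms: 4-acetamidobenzenesulfonyl azide, CC(=O)Nc1ccc(cc1)S(=O)(=O)N=[N+]=[N-]
Why: Regitz diazo transfer to the methylene between the two ketones, the most acidic position of the dione.

Step 8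
Reactants: 9 (1R,2S)-1-[4-(benzyloxy)-3-methoxyphenyl]-1,3-bis[(tert-butyldimethylsilyl)oxy]propan-2-ol; 11 methyl 4-diazo-3,5-dioxocyclohexane-1-carboxylate
Product: 12 methyl 4-{[(1R,2S)-1-[4-(benzyloxy)-3-methoxyphenyl]-1,3-bis[(tert-butyldimethylsilyl)oxy]propan-2-yl]oxy}-3,5-dioxocyclohexane-1-carboxylate (diketone drawn; enol tautomers in equilibrium)
Conditions: Rh2(OAc)4 (2 mol %), 4 Å MS, CH2Cl2, 40 °C, slow addition of 11 (2.5 equiv)
Reagents that add atoms: none
Why: Rh2(OAc)4, a dimer of divalent rhodium, takes up the diazo carbon of 11 and expels N2 to give an electrophilic carbenoid flanked by two acyl groups. The only hydroxyl of 9, on C8, adds through oxygen to give a rhodium-bound oxonium ylide, and a proton shift releases the catalyst and leaves the 2-alkoxy dione, mostly as its enol. The closest known reaction type is the O–H insertion of 2-diazocyclohexane-1,3-diones and related diazo dicarbonyl compounds into alcohols under dirhodium tetracarboxylate catalysis. No ring closes and no stereocentre is created: the C8–O bond is never broken, so 8S is retained, and C2 of the dione is trigonal in the enol. The step needs chemoselectivity for the hydroxyl over the ether oxygens, the two arenes and Wolff rearrangement; the hydroxyl is the only protic and the most basic lone-pair donor, the silyl and aryl ether oxygens are hindered or delocalised, and the neutral medium excludes silyl migration. Slow addition of excess 11 to alcohol and catalyst keeps the carbenoid concentration low, so that capture by the hindered alcohol can compete with carbene dimerisation, and molecular sieves remove water as a competing O–H donor.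

Step 9
Reactants: 12 methyl 4-{[(1R,2S)-1-[4-(benzyloxy)-3-methoxyphenyl]-1,3-bis[(tert-butyldimethylsilyl)oxy]propan-2-yl]oxy}-3,5-dioxocyclohexane-1-carboxylate
Product: 15 methyl 4-{[(1R,2S)-1-[4-(benzyloxy)-3-methoxyphenyl]-1,3-bis[(tert-butyldimethylsilyl)oxy]propan-2-yl]oxy}-3,5-dihydroxybenzoate, via bis(trimethylsilyl) dienol ether 13 (not isolated), via aryl trimethylsilyl ether 14 (not isolated)
Conditions: TMSOTf (2.4 equiv), Et3N, CH2Cl2, 0 °C; pentane extraction; Pd(OAc)2 (1.1 equiv), MeCN, rt; then aq. citric acid, THF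
Reagents that add atoms: none
Why: Saegusa–Ito dehydrogenation: soft enolisation gives the 1,3-bis(silyloxy)diene, divalent palladium adds at the diene terminus next to the ester-bearing carbon, beta-hydride elimination gives a dienone that tautomerises to the arene, and the labile aryl silyl ether is hydrolysed on work-up; palladation at the alkoxy-bearing carbon has no beta hydrogen and is unproductive.

Step 10
Reactants: 15 methyl 4-{[(1R,2S)-1-[4-(benzyloxy)-3-methoxyphenyl]-1,3-bis[(tert-butyldimethylsilyl)oxy]propan-2-yl]oxy}-3,5-dihydroxybenzoate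
Product: 16 methyl 4-{[(1R,2S)-1-[4-(benzyloxy)-3-methoxyphenyl]-1,3-bis[(tert-butyldimethylsilyl)oxy]propan-2-yl]oxy}-3,5-dimethoxybenzoate
Conditions: MeI, K2CO3, DMF, rt
Reagents that add atoms: iodomethane, CI
Why: Williamson methylation of two phenols with a carbonate base; the alkyl silyl ethers, the benzyl ether and the methyl ester are inert.

Step 11
Reactants: 16 methyl 4-{[(1R,2S)-1-[4-(benzyloxy)-3-methoxyphenyl]-1,3-bis[(tert-butyldimethylsilyl)oxy]propan-2-yl]oxy}-3,5-dimethoxybenzoate
Product: 18 1-(4-{[(1R,2S)-1-[4-(benzyloxy)-3-methoxyphenyl]-1,3-bis[(tert-butyldimethylsilyl)oxy]propan-2-yl]oxy}-3,5-dimethoxyphenyl)ethan-1-one, via Weinreb amide 17 (not isolated)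
Conditions: MeNHOMe·HCl, iPrMgCl, THF, −20 °C; then MeMgBr, −20 to 0 °C; aq. NH4Cl
Reagents that add atoms: methylmagnesium bromide, C[Mg]Br
Why: Ester to ketone through a Weinreb amide made in the flask: the magnesium amide converts the unhindered benzoate to the N-methoxy-N-methylamide, and MeMgBr adds once because the chelated adduct survives until the quench.

Step 12
Reactants: 18 1-(4-{[(1R,2S)-1-[4-(benzyloxy)-3-methoxyphenyl]-1,3-bis[(tert-butyldimethylsilyl)oxy]propan-2-yl]oxy}-3,5-dimethoxyphenyl)ethan-1-one
Product: 19 1-(4-{[(1R,2S)-1,3-bis[(tert-butyldimethylsilyl)oxy]-1-(4-hydroxy-3-methoxyphenyl)propan-2-yl]oxy}-3,5-dimethoxyphenyl)ethan-1-one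
Conditions: H2 (1 atm), Pd/C, EtOAc, rt
Reagents that add atoms: none
Why: Hydrogenolysis of an aryl benzyl ether over palladium at 1 atm in a neutral solvent is faster than reduction of the electron-rich aryl ketone, and the bulky silyl ether on C7 shields the benzylic C–O bond.

Step 13
Reactants: 19 1-(4-{[(1R,2S)-1,3-bis[(tert-butyldimethylsilyl)oxy]-1-(4-hydroxy-3-methoxyphenyl)propan-2-yl]oxy}-3,5-dimethoxyphenyl)ethan-1-one
Product: 20 1-(4-{[(1R,2S)-1,3-dihydroxy-1-(4-hydroxy-3-methoxyphenyl)propan-2-yl]oxy}-3,5-dimethoxyphenyl)ethan-1-one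
Conditions: TBAF, AcOH, THF, 0 °C to rt
Reagents that add atoms: none
Why: Fluoride-mediated desilylation of both silyl ethers; acetic acid buffers the alkoxides so that neither silyl migration nor base-induced loss of the aryloxy group can occur, and no bond to C7 or C8 is broken.

## Compound list

1 | methyl (4S)-2,2-dimethyl-1,3-dioxolane-4-carboxylate | COC(=O)[C@@H]1COC(C)(C)O1 | starting material
2 | (4S)-N-methoxy-N,2,2-trimethyl-1,3-dioxolane-4-carboxamide | CON(C)C(=O)[C@@H]1COC(C)(C)O1 | intermediate
3 | 1-(benzyloxy)-4-bromo-2-methoxybenzene | COc1cc(Br)ccc1OCc1ccccc1 | starting material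
4 | [4-(benzyloxy)-3-methoxyphenyl]magnesium bromide | COc1cc([Mg]Br)ccc1OCc1ccccc1 | intermediate (not isolated)
5 | [4-(benzyloxy)-3-methoxyphenyl][(4S)-2,2-dimethyl-1,3-dioxolan-4-yl]methanone | COc1cc(C(=O)[C@@H]2COC(C)(C)O2)ccc1OCc1ccccc1 | intermediate
6 | (R)-[4-(benzyloxy)-3-methoxyphenyl][(4S)-2,2-dimethyl-1,3-dioxolan-4-yl]methanol | COc1cc([C@@H](O)[C@@H]2COC(C)(C)O2)ccc1OCc1ccccc1 | intermediate
7 | {(R)-[4-(benzyloxy)-3-methoxyphenyl][(4S)-2,2-dimethyl-1,3-dioxolan-4-yl]methoxy}(tert-butyl)dimethylsilane | COc1cc([C@@H](O[Si](C)(C)C(C)(C)C)[C@@H]2COC(C)(C)O2)ccc1OCc1ccccc1 | intermediate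
8 | (2S,3R)-3-[4-(benzyloxy)-3-methoxyphenyl]-3-[(tert-butyldimethylsilyl)oxy]propane-1,2-diol | COc1cc([C@@H](O[Si](C)(C)C(C)(C)C)[C@H](CO)O)ccc1OCc1ccccc1 | intermediate
9 | (1R,2S)-1-[4-(benzyloxy)-3-methoxyphenyl]-1,3-bis[(tert-butyldimethylsilyl)oxy]propan-2-ol | COc1cc([C@@H](O[Si](C)(C)C(C)(C)C)[C@H](CO[Si](C)(C)C(C)(C)C)O)ccc1OCc1ccccc1 | intermediate
10 | methyl 3,5-dioxocyclohexane-1-carboxylate | COC(=O)C1CC(=O)CC(=O)C1 | starting material
11 | methyl 4-diazo-3,5-dioxocyclohexane-1-carboxylate | COC(=O)C1CC(=O)C(=[N+]=[N-])C(=O)C1 | intermediate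
12 | methyl 4-{[(1R,2S)-1-[4-(benzyloxy)-3-methoxyphenyl]-1,3-bis[(tert-butyldimethylsilyl)oxy]propan-2-yl]oxy}-3,5-dioxocyclohexane-1-carboxylate | COc1cc([C@@H](O[Si](C)(C)C(C)(C)C)[C@H](CO[Si](C)(C)C(C)(C)C)OC2C(=O)CC(C(=O)OC)CC2=O)ccc1OCc1ccccc1 | intermediate
13 | methyl 4-{[(1R,2S)-1-[4-(benzyloxy)-3-methoxyphenyl]-1,3-bis[(tert-butyldimethylsilyl)oxy]propan-2-yl]oxy}-3,5-bis[(trimethylsilyl)oxy]cyclohexa-2,4-diene-1-carboxylate (C1 epimers) | COc1cc([C@@H](O[Si](C)(C)C(C)(C)C)[C@H](CO[Si](C)(C)C(C)(C)C)OC2=C(O[Si](C)(C)C)CC(C(=O)OC)C=C2O[Si](C)(C)C)ccc1OCc1ccccc1 | intermediate (not isolated)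
14 | methyl 4-{[(1R,2S)-1-[4-(benzyloxy)-3-methoxyphenyl]-1,3-bis[(tert-butyldimethylsilyl)oxy]propan-2-yl]oxy}-3-hydroxy-5-[(trimethylsilyl)oxy]benzoate | COc1cc([C@@H](O[Si](C)(C)C(C)(C)C)[C@H](CO[Si](C)(C)C(C)(C)C)Oc2c(O)cc(C(=O)OC)cc2O[Si](C)(C)C)ccc1OCc1ccccc1 | intermediate (not isolated)
15 | methyl 4-{[(1R,2S)-1-[4-(benzyloxy)-3-methoxyphenyl]-1,3-bis[(tert-butyldimethylsilyl)oxy]propan-2-yl]oxy}-3,5-dihydroxybenzoate | COc1cc([C@@H](O[Si](C)(C)C(C)(C)C)[C@H](CO[Si](C)(C)C(C)(C)C)Oc2c(O)cc(C(=O)OC)cc2O)ccc1OCc1ccccc1 | intermediate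
16 | methyl 4-{[(1R,2S)-1-[4-(benzyloxy)-3-methoxyphenyl]-1,3-bis[(tert-butyldimethylsilyl)oxy]propan-2-yl]oxy}-3,5-dimethoxybenzoate | COc1cc([C@@H](O[Si](C)(C)C(C)(C)C)[C@H](CO[Si](C)(C)C(C)(C)C)Oc2c(OC)cc(C(=O)OC)cc2OC)ccc1OCc1ccccc1 | intermediate
17 | 4-{[(1R,2S)-1-[4-(benzyloxy)-3-methoxyphenyl]-1,3-bis[(tert-butyldimethylsilyl)oxy]propan-2-yl]oxy}-N,3,5-trimethoxy-N-methylbenzamide | COc1cc([C@@H](O[Si](C)(C)C(C)(C)C)[C@H](CO[Si](C)(C)C(C)(C)C)Oc2c(OC)cc(C(=O)N(C)OC)cc2OC)ccc1OCc1ccccc1 | intermediate (not isolated)
18 | 1-(4-{[(1R,2S)-1-[4-(benzyloxy)-3-methoxyphenyl]-1,3-bis[(tert-butyldimethylsilyl)oxy]propan-2-yl]oxy}-3,5-dimethoxyphenyl)ethan-1-one | COc1cc([C@@H](O[Si](C)(C)C(C)(C)C)[C@H](CO[Si](C)(C)C(C)(C)C)Oc2c(OC)cc(C(C)=O)cc2OC)ccc1OCc1ccccc1 | intermediate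
19 | 1-(4-{[(1R,2S)-1,3-bis[(tert-butyldimethylsilyl)oxy]-1-(4-hydroxy-3-methoxyphenyl)propan-2-yl]oxy}-3,5-dimethoxyphenyl)ethan-1-one | COc1cc([C@@H](O[Si](C)(C)C(C)(C)C)[C@H](CO[Si](C)(C)C(C)(C)C)Oc2c(OC)cc(C(C)=O)cc2OC)ccc1O | intermediate
20 | 1-(4-{[(1R,2S)-1,3-dihydroxy-1-(4-hydroxy-3-methoxyphenyl)propan-2-yl]oxy}-3,5-dimethoxyphenyl)ethan-1-one | COc1cc([C@@H](O)[C@H](CO)Oc2c(OC)cc(C(C)=O)cc2OC)ccc1O | target

## Step count and weak points

Total: 13 steps. Longest linear sequence: 12 steps (steps 1 to 6 and 8 to 13, from 1); the diazo dione branch is step 7 alone.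

**Step 8 (key step).** The likeliest failure is slow capture of the carbenoid by the hindered secondary hydroxyl. Carbene dimerisation, insertion into traces of water or electrophilic attack on ring A would then consume the diazo compound and leave 9 unconverted. The fallback forms the ether at carbon by two inversions. It sets out from 9: Mitsunobu esterification (PPh3, DIAD, 4-nitrobenzoic acid, toluene) gives (1R,2R)-1-[4-(benzyloxy)-3-methoxyphenyl]-1,3-bis[(tert-butyldimethylsilyl)oxy]propan-2-yl 4-nitrobenzoate F1. Cold methanolysis (K2CO3, MeOH, 0 °C) gives the threo alcohol (1R,2R)-1-[4-(benzyloxy)-3-methoxyphenyl]-1,3-bis[(tert-butyldimethylsilyl)oxy]propan-2-ol F2. A second Mitsunobu reaction with commercial methyl 4-hydroxy-3,5-dimethoxybenzoate inverts C8 again and comes back to the route at 16.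

**Step 9.** Enolisation may be incomplete or may also take the ester into a ketene acetal, and the palladation may stall on the crowded diene, so that aromatisation stops short. The fallback fixes one enol as its methyl ether first and uses selenoxide elimination. It sets out from 12: TMSCHN2 in MeOH–toluene gives methyl 4-{[(1R,2S)-1-[4-(benzyloxy)-3-methoxyphenyl]-1,3-bis[(tert-butyldimethylsilyl)oxy]propan-2-yl]oxy}-3-methoxy-5-oxocyclohex-3-ene-1-carboxylate F3. LiN(iPr)2 and PhSeCl at −78 °C give the 6-(phenylselanyl) ketone F4. H2O2 and pyridine give the selenoxide F5, which eliminates and tautomerises to methyl 4-{[(1R,2S)-1-[4-(benzyloxy)-3-methoxyphenyl]-1,3-bis[(tert-butyldimethylsilyl)oxy]propan-2-yl]oxy}-3-hydroxy-5-methoxybenzoate F6. Methylation as in step 10 returns to the route at 16.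

**Step 3.** Facial selectivity may be poor if an open Felkin–Anh transition state or chelation through the other ring oxygen competes with the five-membered zinc chelate; the threo epimer would then travel through the route. The fallback replaces substrate control by catalyst control: Noyori transfer hydrogenation of 5 with RuCl(p-cymene)[(S,S)-TsDPEN] in HCO2H–Et3N leads from 5 directly to 6 and makes no new compound. The (S,S) ligand is the one the usual aryl–alkyl model matches to the R carbinol.

**Step 11.** MeMgBr may attack unreacted ester and over-add to the tertiary carbinol if amide formation is incomplete when it is introduced. The fallback goes through the acid. It sets out from 16: LiOH in THF–MeOH–H2O gives 4-{[(1R,2S)-1-[4-(benzyloxy)-3-methoxyphenyl]-1,3-bis[(tert-butyldimethylsilyl)oxy]propan-2-yl]oxy}-3,5-dimethoxybenzoic acid F7. MeLi in THF at 0 °C converts its lithium carboxylate to the methyl ketone and returns to the route at 18.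

**Step 12.** Over-reduction is the risk: hydrogenation of the aryl ketone or hydrogenolysis at benzylic C7 once the phenol is free. The fallback moves the hydrogenolysis ahead of the ketone. It sets out from 16: H2 and Pd/C in EtOAc give methyl 4-{[(1R,2S)-1,3-bis[(tert-butyldimethylsilyl)oxy]-1-(4-hydroxy-3-methoxyphenyl)propan-2-yl]oxy}-3,5-dimethoxybenzoate F8. The sequence of step 11, with one more equivalent of iPrMgCl for the phenol, passes through the phenolic Weinreb amide F9 and comes back to the route at 19.

## Further compounds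

F1 | step 8 | (1R,2R)-1-[4-(benzyloxy)-3-methoxyphenyl]-1,3-bis[(tert-butyldimethylsilyl)oxy]propan-2-yl 4-nitrobenzoate | COc1cc([C@@H](O[Si](C)(C)C(C)(C)C)[C@@H](CO[Si](C)(C)C(C)(C)C)OC(=O)c2ccc(cc2)[N+](=O)[O-])ccc1OCc1ccccc1
F2 | step 8 | (1R,2R)-1-[4-(benzyloxy)-3-methoxyphenyl]-1,3-bis[(tert-butyldimethylsilyl)oxy]propan-2-ol | COc1cc([C@@H](O[Si](C)(C)C(C)(C)C)[C@@H](CO[Si](C)(C)C(C)(C)C)O)ccc1OCc1ccccc1
F3 | step 9 | methyl 4-{[(1R,2S)-1-[4-(benzyloxy)-3-methoxyphenyl]-1,3-bis[(tert-butyldimethylsilyl)oxy]propan-2-yl]oxy}-3-methoxy-5-oxocyclohex-3-ene-1-carboxylate (C1 epimers) | COc1cc([C@@H](O[Si](C)(C)C(C)(C)C)[C@H](CO[Si](C)(C)C(C)(C)C)OC2=C(OC)CC(C(=O)OC)CC2=O)ccc1OCc1ccccc1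
F4 | step 9 | methyl 4-{[(1R,2S)-1-[4-(benzyloxy)-3-methoxyphenyl]-1,3-bis[(tert-butyldimethylsilyl)oxy]propan-2-yl]oxy}-3-methoxy-5-oxo-6-(phenylselanyl)cyclohex-3-ene-1-carboxylate | COc1cc([C@@H](O[Si](C)(C)C(C)(C)C)[C@H](CO[Si](C)(C)C(C)(C)C)OC2=C(OC)CC(C(=O)OC)C([Se]c3ccccc3)C2=O)ccc1OCc1ccccc1
F5 | step 9 | methyl 4-{[(1R,2S)-1-[4-(benzyloxy)-3-methoxyphenyl]-1,3-bis[(tert-butyldimethylsilyl)oxy]propan-2-yl]oxy}-3-methoxy-5-oxo-6-(phenylseleninyl)cyclohex-3-ene-1-carboxylate | COc1cc([C@@H](O[Si](C)(C)C(C)(C)C)[C@H](CO[Si](C)(C)C(C)(C)C)OC2=C(OC)CC(C(=O)OC)C([Se](=O)c3ccccc3)C2=O)ccc1OCc1ccccc1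
F6 | step 9 | methyl 4-{[(1R,2S)-1-[4-(benzyloxy)-3-methoxyphenyl]-1,3-bis[(tert-butyldimethylsilyl)oxy]propan-2-yl]oxy}-3-hydroxy-5-methoxybenzoate | COc1cc([C@@H](O[Si](C)(C)C(C)(C)C)[C@H](CO[Si](C)(C)C(C)(C)C)Oc2c(OC)cc(C(=O)OC)cc2O)ccc1OCc1ccccc1
F0 | step 3 | none | none
F7 | step 11 | 4-{[(1R,2S)-1-[4-(benzyloxy)-3-methoxyphenyl]-1,3-bis[(tert-butyldimethylsilyl)oxy]propan-2-yl]oxy}-3,5-dimethoxybenzoic acid | COc1cc([C@@H](O[Si](C)(C)C(C)(C)C)[C@H](CO[Si](C)(C)C(C)(C)C)Oc2c(OC)cc(C(=O)O)cc2OC)ccc1OCc1ccccc1
F8 | step 12 | methyl 4-{[(1R,2S)-1,3-bis[(tert-butyldimethylsilyl)oxy]-1-(4-hydroxy-3-methoxyphenyl)propan-2-yl]oxy}-3,5-dimethoxybenzoate | COc1cc([C@@H](O[Si](C)(C)C(C)(C)C)[C@H](CO[Si](C)(C)C(C)(C)C)Oc2c(OC)cc(C(=O)OC)cc2OC)ccc1O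
F9 | step 12 | 4-{[(1R,2S)-1,3-bis[(tert-butyldimethylsilyl)oxy]-1-(4-hydroxy-3-methoxyphenyl)propan-2-yl]oxy}-N,3,5-trimethoxy-N-methylbenzamide | COc1cc([C@@H](O[Si](C)(C)C(C)(C)C)[C@H](CO[Si](C)(C)C(C)(C)C)Oc2c(OC)cc(C(=O)N(C)OC)cc2OC)ccc1O
A1 | alternative 1 | (2S)-2-[2,6-dimethoxy-4-(2-methyl-1,3-dioxolan-2-yl)phenoxy]-3-[(triisopropylsilyl)oxy]propanal | O=C[C@H](CO[Si](C(C)C)(C(C)C)C(C)C)Oc1c(OC)cc(C2(C)OCCO2)cc1OC
A2 | alternative 1 | [4-(benzyloxy)-3-methoxyphenyl]titanium triisopropoxide | COc1cc([Ti](OC(C)C)(OC(C)C)OC(C)C)ccc1OCc1ccccc1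
A3 | alternative 1 | (1R,2S)-1-[4-(benzyloxy)-3-methoxyphenyl]-2-[2,6-dimethoxy-4-(2-methyl-1,3-dioxolan-2-yl)phenoxy]-3-[(triisopropylsilyl)oxy]propan-1-ol | COc1cc([C@@H](O)[C@H](CO[Si](C(C)C)(C(C)C)C(C)C)Oc2c(OC)cc(C3(C)OCCO3)cc2OC)ccc1OCc1ccccc1
A4 | alternative 2 | ethyl (2S,3R)-3-[4-(benzyloxy)-3-methoxyphenyl]-3-[(tert-butyldimethylsilyl)oxy]-2-{[(4-nitrophenyl)sulfonyl]oxy}propanoate | COc1cc([C@@H](O[Si](C)(C)C(C)(C)C)[C@@H](C(=O)OCC)OS(=O)(=O)c2ccc(cc2)[N+](=O)[O-])ccc1OCc1ccccc1
A5 | alternative 2 | 1-(4-hydroxy-3,5-dimethoxyphenyl)ethan-1-one | CC(=O)c1cc(OC)c(O)c(OC)c1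
A6 | alternative 2 | ethyl (2R,3R)-2-(4-acetyl-2,6-dimethoxyphenoxy)-3-[4-(benzyloxy)-3-methoxyphenyl]-3-[(tert-butyldimethylsilyl)oxy]propanoate | COc1cc([C@@H](O[Si](C)(C)C(C)(C)C)[C@H](C(=O)OCC)Oc2c(OC)cc(C(C)=O)cc2OC)ccc1OCc1ccccc1
A7 | alternative 3 | ethyl 3-[4-(benzyloxy)-3-methoxyphenyl]-2-[2,6-dimethoxy-4-(2-methyl-1,3-dioxolan-2-yl)phenoxy]-3-oxopropanoate (racemic) | COc1cc(C(=O)C(C(=O)OCC)Oc2c(OC)cc(C3(C)OCCO3)cc2OC)ccc1OCc1ccccc1
A8 | alternative 3 | ethyl (2R,3R)-3-[4-(benzyloxy)-3-methoxyphenyl]-2-[2,6-dimethoxy-4-(2-methyl-1,3-dioxolan-2-yl)phenoxy]-3-hydroxypropanoate | COc1cc([C@@H](O)[C@H](C(=O)OCC)Oc2c(OC)cc(C3(C)OCCO3)cc2OC)ccc1OCc1ccccc1
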